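Numbering used throughout: ring carbons C1–C10 (C3 carries the isobutyrate, C6 and C8 the lactone oxygens, C10 the C14H2OH group), C11–C13 are the α-methylene lactone carbons, C15 is the butenolide carbonyl.
Retrosynthetic cuts, in order: O14–Si and O3–acyl; O8–C12 (hydro-acyloxylation of an 8,9-alkene); C4=C5 (selenoxide) and C3–H (ketone reduction); C4–C15 (Claisen onto a C6 carbonate) and C11–C12 (alkyne carbonylation); then C1–C10 with C3–C8 re-joined, giving a cyclohexanol; its vinyl, alkynyl and alkenyl groups come off to (R)-4-hydroxycyclohexenone.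
Enabling feature: the oxygenated C3 lies two atoms from C1 and C8 two atoms from C10, so C1=C2–C3(O−)–C8–C9=C10 is an oxy-Cope array; the ten-membered ring is a cyclohexane (C3–C8, the six carbons of the enone) enlarged by C1, C2, C9 and C10.
Forward order of rings: cyclohexane C3–C8 (given), then the ten-membered ring by ring expansion, then the γ-lactone through C15 (later the butenolide), then the α-methylene lactone through C12.
Stereochemistry: C6 from the chiral pool; C7 by hydroxyl-directed conjugate alkynylation; C8 (temporary) by equilibration; C10 by chair chirality transfer in the [3,3] shift; C3 by CBS reduction; C8 (final) by lactonisation on the alkene face fixed by C7.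

Key step: step 7

Assumption: (4R)-4-hydroxycyclohex-2-en-1-one (3) and the silyl propargyl ether 1 are taken as purchasable in the purity needed; descriptors of ring compounds from 15 on use the numbering above.

Step 1
Reactants: 1 tert-butyl(diphenyl)(prop-2-yn-1-yloxy)silane
Product: 2 tert-butyl(diphenyl){[(2E)-3-(4,4,5,5-tetramethyl-1,3,2-dioxaborolan-2-yl)prop-2-en-1-yl]oxy}silane
Conditions: pinacolborane, Cp2Zr(H)Cl (5 mol %), Et3N (10 mol %), neat, 60 °C
Reagents that add atoms: pinacolborane, B1OC(C)(C)C(C)(C)O1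
Why: Zirconium-catalysed hydroboration of a terminal alkyne (syn addition, boron on the terminal carbon) should give the (E)-alkenylboronate that becomes C9=C10–C14.

Step 2
Reactants: 3 (4R)-4-hydroxycyclohex-2-en-1-one
Product: 4 (4R)-4-hydroxy-2-iodocyclohex-2-en-1-one
Conditions: I2, pyridine, CH2Cl2, 0 °C to rt
Reagents that add atoms: iodine, II
Why: α-Iodination of the enone (conjugate addition of pyridine, iodination of the enolate, elimination) should place iodine on C8 without touching C6.

Step 3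
Reactants: 4 (4R)-4-hydroxy-2-iodocyclohex-2-en-1-one; 2 the (E)-alkenylboronate
Product: 5 (4R)-2-[(1E)-3-{[tert-butyl(diphenyl)silyl]oxy}prop-1-en-1-yl]-4-hydroxycyclohex-2-en-1-one
Conditions: PdCl2(dppf) (5 mol %), AsPh3, Cs2CO3, DMF/THF/H2O, rt
Reagents that add atoms: none
Why: Suzuki–Miyaura coupling of the α-iodoenone with the alkenylboronate should join C8 to C9 with retention of the (E)-geometry.

Step 4
Reactants: 5 the 2-alkenyl-4-hydroxy enone
Product: 7 (2S,3R,4R)-2-[(1E)-3-{[tert-butyl(diphenyl)silyl]oxy}prop-1-en-1-yl]-3-ethynyl-4-hydroxycyclohexan-1-one, via silyl alkynyl ketone 6 (not isolated)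
Conditions: Me3SiC≡CLi (from Me3SiC≡CH, n-BuLi), Me2AlCl, toluene/Et2O, −20 to 0 °C; aqueous work-up; then K2CO3, MeOH, 0 °C
Reagents that add atoms: dimethyl[(trimethylsilyl)ethynyl]aluminium, C[Al](C)C#C[Si](C)(C)C
Why: Hydroxyl-directed conjugate alkynylation, in which the aluminium alkoxide at O6 should deliver the alkynyl group to C7 on its own face (C7–C11 cis to O6); methanolic K2CO3 should then cleave the C–Si bond and equilibrate the enolisable C8 to the trans-diequatorial ketone.

Step 5
Reactants: 7 the hydroxy ketone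
Product: 8 (1R,2R,3S)-3-[(1E)-3-{[tert-butyl(diphenyl)silyl]oxy}prop-1-en-1-yl]-2-ethynyl-4-oxocyclohexyl methyl carbonate
Conditions: ClCO2Me, pyridine, DMAP (cat.), CH2Cl2, 0 °C
Reagents that add atoms: methyl chloroformate, COC(=O)Cl
Why: O-Acylation should give the methyl carbonate, which protects O6 now and later supplies C15.

Step 6
Reactants: 8 the keto carbonate
Product: 9 (1R,2R,3S,4S)-3-[(1E)-3-{[tert-butyl(diphenyl)silyl]oxy}prop-1-en-1-yl]-4-ethenyl-2-ethynyl-4-hydroxycyclohexyl methyl carbonate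
Conditions: CH2=CHMgBr, CeCl3 (dried), THF, −78 °C; aq. NH4Cl; minor C3 epimer removed by chromatography
Reagents that add atoms: vinylmagnesium bromide, C=C[Mg]Br
Why: Organocerium 1,2-addition (no enolisation of the acidic C8–H) should occur by equatorial attack, trans to the equatorial alkenyl group on C8, giving the trans-1,2-dialkenyl carbinol in which C3 is a temporary stereocentre.

Step 7
Reactants: 9 the trans-1,2-dialkenyl cyclohexanol
Product: 12 (1R,2R,3E,5R)-5-({[tert-butyl(diphenyl)silyl]oxy}methyl)-2-ethynyl-8-oxocyclodec-3-en-1-yl methyl carbonate, via potassium alkoxide 10 (not isolated), via potassium enolate 11 (not isolated)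
Conditions: KN(SiMe3)2 (1.1 equiv), 18-crown-6, THF, −78 to −30 °C; then aq. NH4Cl at −78 °C
Reagents that add atoms: none
Why: The potassium alkoxide 10 should undergo a concerted, charge-accelerated [3,3]-sigmatropic shift of the 1,5-diene C1=C2–C3(O−)–C8–C9=C10 (anionic oxy-Cope rearrangement, the established entry from 1,2-dialkenylcyclohexanols to cyclodec-5-enones), forming C1–C10 as C3–C8 breaks and giving enolate 11, which is protonated on work-up. The ten-membered carbocycle is closed by a four-carbon ring expansion of the cyclohexane through a six-membered chair transition state, not by an end-to-end cyclisation, and the alkoxide-to-enolate change pays for the ring strain. C10, the only new stereocentre, is set by suprafacial chirality transfer from C8: with the vinyl group on C3 and the (E)-propenyl group on C8 both equatorial, C1 bonds to the face of C9=C10 that the C8 configuration presents, which places C14 equatorial in the chair and gives 10R. The same chair delivers the (E)-C8=C9 alkene and leaves C6 and C7 untouched. The step needs the chair [3,3] path to prevail over boat geometry and over heterolytic C3–C8 cleavage; the trans-diequatorial alkenyl groups, the (E)-geometry of C9=C10 and the low temperature allowed by the crown-ether-separated alkoxide secure this, and O3 and O6 are trans on the ring so the alkoxide cannot reach the carbonate.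

Step 8
Reactants: 12 the ethynyl cyclodecenone
Product: 13 2-[(1R,2E,4R,10R)-4-({[tert-butyl(diphenyl)silyl]oxy}methyl)-10-[(methoxycarbonyl)oxy]-7-oxocyclodec-2-en-1-yl]prop-2-enoic acid
Conditions: Pd(OAc)2 (5 mol %), Xantphos (10 mol %), HCO2H, Ac2O (20 mol %), toluene, 80 °C
Reagents that add atoms: formic acid, O=CO
Why: Palladium hydride-mediated Markovnikov hydrocarboxylation of the terminal alkyne (formic acid as the source of CO and water) should give the 2-substituted acrylic acid, that is C11(=C13)–C12O2H; no stereocentre is involved.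

Step 9
Reactants: 13 the keto carbonate acrylic acid
Product: 15 phenylselanyl keto lactone acid (3-oxo; 4-SePh; 15,6-γ-lactone; 8E; 7-(1-carboxyvinyl); 6R,7R,10R; both C4 epimers), via dipotassium lactone enolate 14 (not isolated)
Conditions: KN(SiMe3)2 (2.1 equiv), THF, −78 to 0 °C; then PhSeBr (1.0 equiv), −78 °C; aq. HCl work-up
Reagents that add atoms: benzeneselenenyl bromide, Br[Se]c1ccccc1
Why: Intramolecular Claisen (Dieckmann-type) acylation, in which only the C4 enolate of the equilibrating ketone enolates can reach the C6 carbonate (5-exo-trig, γ-lactone) and loss of methoxide plus deprotonation of the β-keto lactone drive the closure; the enolate is then selenenylated at C4, where both epimers are usable.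

Step 10
Reactants: 15 the phenylselanyl keto lactone acid
Product: 18 hydroxy butenolide acid (3S,6R,7R,10R; 4-en-15,6-olide; 8E; 7-(1-carboxyvinyl); 14-O-silyl), via seleno alcohol 16 (not isolated), via selenoxide 17 (not isolated)
Conditions: (R)-2-methyl-CBS-oxazaborolidine (0.5 equiv), catecholborane (3 equiv), toluene/CH2Cl2, −78 to −40 °C; then 30% H2O2, THF, 0 °C to rt
Reagents that add atoms: none
Why: CBS reduction, where the catalyst distinguishes the quaternary C4 flank from the C2 methylene and should deliver hydride to give 3S, followed by oxidation to the selenoxide and syn-elimination toward C5–H (away from the oxygen-bearing C3), which should unveil the butenolide.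

Step 11
Reactants: 18 the hydroxy butenolide acid
Product: 19 14-O-silyl 3-hydroxy bis-lactone (3S,6R,7S,8R,10R; 12,8-olide with 11(13)-methylene; 4-en-15,6-olide)
Conditions: TfOH (10 mol %), CH2Cl2, 0 °C
Reagents that add atoms: none
Why: Brønsted acid-catalysed intramolecular hydro-acyloxylation of the strained (E)-8,9-alkene (5-exo closure to the γ-lactone, proton to C9); with H7 in the alkene plane (allylic strain minimum) the carboxyl group should add to the face of C8 opposite to the ring bond C7–C6, giving the trans-fused lactone (8R).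

Step 12
Reactants: 19 the 3-hydroxy bis-lactone
Product: 20 14-O-silyl 3-isobutyrate (3S,6R,7S,8R,10R)
Conditions: (i-PrCO)2O, Et3N, DMAP (cat.), CH2Cl2, 0 °C
Reagents that add atoms: isobutyric anhydride, CC(C)C(=O)OC(=O)C(C)C
Why: DMAP-catalysed acylation of the only free hydroxyl group (C3–OH) should give the isobutyrate with retention at C3.

Step 13
Reactants: 20 the silyl ether
Product: 21 (3S,6R,7S,8R,10R)-14-hydroxy-3-(2-methylpropanoyloxy)germacra-4,11(13)-diene-12,8:15,6-diolide (target)
Conditions: HF·pyridine, THF, 0 °C to rt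
Reagents that add atoms: none
Why: Fluoride-mediated cleavage of the silyl ether should free the C14 hydroxyl group while sparing the α-methylene lactone, the butenolide and the ester.

Compound list
1 | tert-butyl(diphenyl)(prop-2-yn-1-yloxy)silane | C#CCO[Si](c4ccccc4)(c5ccccc5)C(C)(C)C | starting material
2 | tert-butyl(diphenyl){[(2E)-3-(4,4,5,5-tetramethyl-1,3,2-dioxaborolan-2-yl)prop-2-en-1-yl]oxy}silane | CC1(C)OB(/C=C/CO[Si](c4ccccc4)(c5ccccc5)C(C)(C)C)OC1(C)C | intermediate
3 | (4R)-4-hydroxycyclohex-2-en-1-one | O=C1C=C[C@H](O)CC1 | starting material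
4 | (4R)-4-hydroxy-2-iodocyclohex-2-en-1-one | O=C1C(I)=C[C@H](O)CC1 | intermediate
5 | (4R)-2-[(1E)-3-{[tert-butyl(diphenyl)silyl]oxy}prop-1-en-1-yl]-4-hydroxycyclohex-2-en-1-one | O=C1C(/C=C/CO[Si](c4ccccc4)(c5ccccc5)C(C)(C)C)=C[C@H](O)CC1 | intermediate
6 | (3R,4R)-2-[(1E)-3-{[tert-butyl(diphenyl)silyl]oxy}prop-1-en-1-yl]-4-hydroxy-3-[(trimethylsilyl)ethynyl]cyclohexan-1-one (C2 epimers) | O=C1C(/C=C/CO[Si](c4ccccc4)(c5ccccc5)C(C)(C)C)[C@H](C#C[Si](C)(C)C)[C@H](O)CC1 | intermediate (not isolated)
7 | (2S,3R,4R)-2-[(1E)-3-{[tert-butyl(diphenyl)silyl]oxy}prop-1-en-1-yl]-3-ethynyl-4-hydroxycyclohexan-1-one | O=C1[C@@H](/C=C/CO[Si](c4ccccc4)(c5ccccc5)C(C)(C)C)[C@H](C#C)[C@H](O)CC1 | intermediate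
8 | (1R,2R,3S)-3-[(1E)-3-{[tert-butyl(diphenyl)silyl]oxy}prop-1-en-1-yl]-2-ethynyl-4-oxocyclohexyl methyl carbonate | O=C1[C@@H](/C=C/CO[Si](c4ccccc4)(c5ccccc5)C(C)(C)C)[C@H](C#C)[C@H](OC(=O)OC)CC1 | intermediate
9 | (1R,2R,3S,4S)-3-[(1E)-3-{[tert-butyl(diphenyl)silyl]oxy}prop-1-en-1-yl]-4-ethenyl-2-ethynyl-4-hydroxycyclohexyl methyl carbonate | C=C[C@]1(O)[C@@H](/C=C/CO[Si](c4ccccc4)(c5ccccc5)C(C)(C)C)[C@H](C#C)[C@H](OC(=O)OC)CC1 | intermediate
10 | potassium alkoxide of 9 | [K+].C=C[C@]1([O-])[C@@H](/C=C/CO[Si](c4ccccc4)(c5ccccc5)C(C)(C)C)[C@H](C#C)[C@H](OC(=O)OC)CC1 | intermediate (not isolated)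
11 | potassium (Z)-enolate (C2=C3–O−) of 12 | [K+].[O-]/C1=C\C[C@@H](CO[Si](c4ccccc4)(c5ccccc5)C(C)(C)C)/C=C/[C@H](C#C)[C@H](OC(=O)OC)CC1 | intermediate (not isolated)
12 | (1R,2R,3E,5R)-5-({[tert-butyl(diphenyl)silyl]oxy}methyl)-2-ethynyl-8-oxocyclodec-3-en-1-yl methyl carbonate | O=C1CC[C@@H](OC(=O)OC)[C@@H](C#C)/C=C/[C@H](CO[Si](c4ccccc4)(c5ccccc5)C(C)(C)C)CC1 | intermediate
13 | 2-[(1R,2E,4R,10R)-4-({[tert-butyl(diphenyl)silyl]oxy}methyl)-10-[(methoxycarbonyl)oxy]-7-oxocyclodec-2-en-1-yl]prop-2-enoic acid | O=C1CC[C@@H](OC(=O)OC)[C@@H](C(=C)C(=O)O)/C=C/[C@H](CO[Si](c4ccccc4)(c5ccccc5)C(C)(C)C)CC1 | intermediate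
14 | dipotassium salt (carboxylate and C3–C4 enolate) of the β-keto 15,6-lactone acid | [K+].[K+].[O-]C(=O)C(=C)[C@H]1/C=C/[C@H](CO[Si](c4ccccc4)(c5ccccc5)C(C)(C)C)CCC([O-])=C2C[C@H]1OC2=O | intermediate (not isolated)
15 | phenylselanyl keto lactone acid (3-oxo; 4-SePh; 15,6-γ-lactone; 8E; 6R,7R,10R; C4 epimers) | OC(=O)C(=C)[C@H]1/C=C/[C@H](CO[Si](c4ccccc4)(c5ccccc5)C(C)(C)C)CCC(=O)C2([Se]c6ccccc6)C[C@H]1OC2=O | intermediate
16 | seleno alcohol (3S,6R,7R,10R; 4-SePh) | OC(=O)C(=C)[C@H]1/C=C/[C@H](CO[Si](c4ccccc4)(c5ccccc5)C(C)(C)C)CC[C@H](O)C2([Se]c6ccccc6)C[C@H]1OC2=O | intermediate (not isolated)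
17 | selenoxide of 16 | OC(=O)C(=C)[C@H]1/C=C/[C@H](CO[Si](c4ccccc4)(c5ccccc5)C(C)(C)C)CC[C@H](O)C2([Se](=O)c6ccccc6)C[C@H]1OC2=O | intermediate (not isolated)
18 | hydroxy butenolide acid (3S,6R,7R,10R; 4-en-15,6-olide; 8E) | OC(=O)C(=C)[C@H]1/C=C/[C@H](CO[Si](c4ccccc4)(c5ccccc5)C(C)(C)C)CC[C@H](O)C2=C[C@H]1OC2=O | intermediate
19 | 14-O-silyl 3-hydroxy bis-lactone (3S,6R,7S,8R,10R) | C=C1C(=O)O[C@@H]2C[C@H](CO[Si](c4ccccc4)(c5ccccc5)C(C)(C)C)CC[C@H](O)C3=C[C@@H](OC3=O)[C@@H]12 | intermediate
20 | 14-O-silyl 3-isobutyrate (3S,6R,7S,8R,10R) | C=C1C(=O)O[C@@H]2C[C@H](CO[Si](c4ccccc4)(c5ccccc5)C(C)(C)C)CC[C@H](OC(=O)C(C)C)C3=C[C@@H](OC3=O)[C@@H]12 | intermediate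
21 | (3S,6R,7S,8R,10R)-14-hydroxy-3-(2-methylpropanoyloxy)germacra-4,11(13)-diene-12,8:15,6-diolide | C=C1C(=O)O[C@@H]2C[C@H](CO)CC[C@H](OC(=O)C(C)C)C3=C[C@@H](OC3=O)[C@@H]12 | target

Total step count: 13. Longest linear sequence: 12 steps (3 to 21 through steps 2–13; equally 1 to 21 through steps 1 and 3–13).

Steps most likely to fail

Step 11. What may go wrong: closure to the six-membered lactone, addition of the carboxyl group to the other alkene face (cis-fused lactone, wrong C8), or hydride shift and transannular capture of the C8 cation. The fallback sets out from 13 and comes back at 19. The Claisen closure of step 9 is run with S-phenyl benzenethiosulfonate in place of PhSeBr to give the phenylthio keto lactone acid F1. CBS reduction as in step 10 gives the phenylthio hydroxy lactone acid F2. Iodolactonisation (I2, NaHCO3, MeCN, 0 °C; anti addition, 5-exo) gives the 9-iodo lactone F3. Radical deiodination (Bu3SnH, Et3B, air, toluene, 0 °C) gives the phenylthio bis-lactone F4; no butenolide is present yet to trap the C9 radical, and the C–S bond reacts far more slowly than C–I. Sulfoxide formation (m-CPBA, CH2Cl2, −78 °C) and thermal syn-elimination (toluene, 90 °C) then give 19.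

Step 4. What may go wrong: loss of hydroxyl direction (1,2-addition, or delivery anti to O6) and migration of the 9,10-alkene into conjugation while C8 is equilibrated. The fallback sets out from 5 and comes back at 7. Mitsunobu inversion of the allylic alcohol (4-nitrobenzoic acid, DIAD, PPh3, THF) gives the (4S)-4-nitrobenzoate F5. Silyl triflate-promoted conjugate addition of Me2AlC≡CSiMe3 (Me3SiOTf, THF, −78 °C) should now occur under ordinary steric control anti to the C6 ester; K2CO3/MeOH then cleaves ester, silyl enol ether and C–Si bond and equilibrates C8, giving the C6 epimer of 7, F6. A second Mitsunobu inversion gives the 4-nitrobenzoate of 7, F7, and K2CO3/MeOH returns 7.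

Step 8. What may go wrong: palladium hydride-induced isomerisation of the strained (E)-8,9-alkene, or carboxylation at the terminal alkyne carbon. The fallback sets out from 12 and comes back at 13. Bromoboration of the terminal alkyne with B-bromo-9-borabicyclo[3.3.1]nonane (CH2Cl2, 0 °C) followed by protodeboronation (AcOH) gives the 2-bromoalkene F8. Hydroxycarbonylation of the alkenyl bromide (Pd(PPh3)4, CO (1 atm), H2O, Et3N, DMF, 60 °C), in which the base removes HBr at once, gives 13.

Further compounds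
F1 | step 11 | phenylthio keto lactone acid (4-SPh analogue of 15; C4 epimers) | OC(=O)C(=C)[C@H]1/C=C/[C@H](CO[Si](c4ccccc4)(c5ccccc5)C(C)(C)C)CCC(=O)C2(Sc6ccccc6)C[C@H]1OC2=O
F2 | step 11 | phenylthio hydroxy lactone acid (3S; 4-SPh) | OC(=O)C(=C)[C@H]1/C=C/[C@H](CO[Si](c4ccccc4)(c5ccccc5)C(C)(C)C)CC[C@H](O)C2(Sc6ccccc6)C[C@H]1OC2=O
F3 | step 11 | 9-iodo 12,8-lactone (I anti to O8; 4-SPh; 3-OH) | C=C1C(=O)O[C@@H]2[C@H](I)[C@H](CO[Si](c4ccccc4)(c5ccccc5)C(C)(C)C)CC[C@H](O)C3(Sc6ccccc6)C[C@@H](OC3=O)[C@@H]12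
F4 | step 11 | phenylthio bis-lactone (4-SPh; 3-OH; 12,8-olide) | C=C1C(=O)O[C@@H]2C[C@H](CO[Si](c4ccccc4)(c5ccccc5)C(C)(C)C)CC[C@H](O)C3(Sc6ccccc6)C[C@@H](OC3=O)[C@@H]12
F5 | step 4 | (1S)-3-[(1E)-3-{[tert-butyl(diphenyl)silyl]oxy}prop-1-en-1-yl]-4-oxocyclohex-2-en-1-yl 4-nitrobenzoate | O=C1C(/C=C/CO[Si](c4ccccc4)(c5ccccc5)C(C)(C)C)=C[C@@H](OC(=O)c7ccc(cc7)[N+](=O)[O-])CC1
F6 | step 4 | (2S,3R,4S)-2-[(1E)-3-{[tert-butyl(diphenyl)silyl]oxy}prop-1-en-1-yl]-3-ethynyl-4-hydroxycyclohexan-1-one (C6 epimer of 7) | O=C1[C@@H](/C=C/CO[Si](c4ccccc4)(c5ccccc5)C(C)(C)C)[C@H](C#C)[C@@H](O)CC1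
F7 | step 4 | (1R,2R,3S)-3-[(1E)-3-{[tert-butyl(diphenyl)silyl]oxy}prop-1-en-1-yl]-2-ethynyl-4-oxocyclohexyl 4-nitrobenzoate | O=C1[C@@H](/C=C/CO[Si](c4ccccc4)(c5ccccc5)C(C)(C)C)[C@H](C#C)[C@H](OC(=O)c7ccc(cc7)[N+](=O)[O-])CC1
F8 | step 8 | 2-bromoalkene analogue of 12 (C7 bearing C(Br)=CH2) | O=C1CC[C@@H](OC(=O)OC)[C@@H](C(Br)=C)/C=C/[C@H](CO[Si](c4ccccc4)(c5ccccc5)C(C)(C)C)CC1
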